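**Retrosynthetic overview**
1. The acid comes from its ethyl ester by saponification (last step).
2. The dihydropyran, the only ring, is closed in the penultimate step by ring-closing metathesis at C4=C5 of an acyclic diene ether.
3. The ether O1–C6 comes from a palladium π-allyl etherification of an (S)-α-methylene-β-hydroxy ester with a 2-(homofarnesyl)allyl acetate.
4. The key C2–C3 bond and the stereocentre come from allyl acetate used with reversed polarity (a nucleophilic σ-allyl iridium) on ethyl 2-(hydroxymethyl)acrylate at the alcohol oxidation level, so the unstable 2-formylacrylate is never handled.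
5. The side chain comes from the methallyl alcohol dianion (a d3 allyl donor) and (2E,6E)-farnesyl bromide.

Assumption: the target is the 2S enantiomer with both chain olefins E, as the SMILES reads, and farnesyl bromide is bought as the pure E,E isomer.

Step 1
Reactants: 1 2-methylprop-2-en-1-ol (methallyl alcohol); 2 (2E,6E)-1-bromo-3,7,11-trimethyldodeca-2,6,10-triene (farnesyl bromide)
Product: 5 (5E,9E)-6,10,14-trimethyl-2-methylidenepentadeca-5,9,13-trien-1-yl acetate, via methallyl alcohol dianion 3 (not isolated), via lithium alkoxide 4 (not isolated)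
Conditions: n-BuLi (2.1 equiv per 1), TMEDA, Et2O, 0 °C to rt, 24 h; 3 (1.5 equiv) then 2, THF, −78 to 0 °C; then Ac2O, 0 °C
Reagents that add atoms: acetic anhydride, CC(=O)OC(C)=O
Why: Alkylation of the Carlson dianion of methallyl alcohol (alkoxide-directed allylic lithiation, two equivalent CH2 termini) by SN2 attack on the primary allylic bromide keeps both E olefins, and the lithium alkoxide is O-acetylated in the same flask.

Step 2
Reactants: 6 ethyl 2-(hydroxymethyl)prop-2-enoate; 7 prop-2-en-1-yl acetate (allyl acetate)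
Product: 9 ethyl (3S)-3-hydroxy-2-methylidenehex-5-enoate, via ethyl 2-formylprop-2-enoate 8 (not isolated)
Conditions: [Ir(cod)Cl]2 (2.5 mol %), (S)-SEGPHOS (5 mol %), 4-cyano-3-nitrobenzoic acid (10 mol %), Cs2CO3 (20 mol %), 7 (5 equiv), BHT (1 mol %), THF, 100 °C, sealed tube
Reagents that add atoms: none
Why: Proposed new method: this extends Krische's iridium-catalysed transfer-hydrogenative C–H allylation of primary alcohols (known for benzylic and simple allylic alcohols) to an acrylate-bearing allylic alcohol; 6 is dehydrogenated at iridium to enal 8, which stays at low concentration and is captured at once by the nucleophilic σ-allyl trivalent iridium species made from allyl acetate (normally a π-allyl electrophile, here used with reversed polarity, so two carbons that are both electrophilic in their usual roles are joined); the closed chair transition state on the (S)-SEGPHOS cyclometallated C,O-benzoate complex should give the 3S carbinol, the sense I recall for benzylic alcohols and 1,3-diols (S ligand gives S when the substrate-derived group outranks allyl); the closest known reactions are the Krische allylation of cinnamyl-type alcohols and his 2-(alkoxycarbonyl)allylation, where an acrylate survives the same iridium hydride conditions.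

Step 3
Reactants: 9 ethyl (3S)-3-hydroxy-2-methylidenehex-5-enoate; 5 (5E,9E)-6,10,14-trimethyl-2-methylidenepentadeca-5,9,13-trien-1-yl acetate
Product: 11 ethyl (3S)-2-methylidene-3-{[(5E,9E)-6,10,14-trimethyl-2-methylidenepentadeca-5,9,13-trien-1-yl]oxy}hex-5-enoate, via zinc alkoxide 10 (not isolated)
Conditions: Et2Zn (0.5 equiv), THF, 0 °C to rt; then 5 (1.2 equiv), Pd(OAc)2 (5 mol %), 2-(di-tert-butylphosphino)biphenyl (10 mol %), NH4OAc (10 mol %), rt
Reagents that add atoms: none
Why: Tsuji–Trost O-allylation in Lee's zinc alkoxide variant: the 2-substituted π-allyl palladium from 5 has two equivalent CH2 termini, so only one ether can form, and the near-neutral zinc alkoxide leaves the acrylate and the C3 stereocentre (S, not touched) intact.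

Step 4
Reactants: 11 ethyl (3S)-2-methylidene-3-{[(5E,9E)-6,10,14-trimethyl-2-methylidenepentadeca-5,9,13-trien-1-yl]oxy}hex-5-enoate
Product: 12 ethyl 2-[(2S)-5-[(3E,7E)-4,8,12-trimethyltrideca-3,7,11-trien-1-yl]-3,6-dihydro-2H-pyran-2-yl]prop-2-enoate
Conditions: second-generation Grubbs catalyst (H2IMes)(PCy3)Cl2Ru=CHPh (5 mol %), CH2Cl2 (0.005 M), 40 °C
Reagents that add atoms: none
Why: Ring-closing metathesis: ruthenium loads at the monosubstituted allyl olefin and closes the six-membered ring onto the 1,1-disubstituted allyl ether olefin, much faster than any reaction of the electron-poor acrylate or the trisubstituted chain olefins, and the ring enforces the geometry of the new olefin.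

Step 5
Reactants: 12 ethyl 2-[(2S)-5-[(3E,7E)-4,8,12-trimethyltrideca-3,7,11-trien-1-yl]-3,6-dihydro-2H-pyran-2-yl]prop-2-enoate
Product: 13 2-[(2S)-5-[(3E,7E)-4,8,12-trimethyltrideca-3,7,11-trien-1-yl]-3,6-dihydro-2H-pyran-2-yl]prop-2-enoic acid (CNP0171598.1)
Conditions: LiOH·H2O (3 equiv), THF/H2O 3:1, 0 °C to rt; then 1 M HCl to pH 3, 0 °C
Reagents that add atoms: lithium hydroxide (as LiOH·H2O), [Li+].[OH-]
Why: Saponification of the ethyl ester; C2 carries no acidic hydrogen because the acrylate is cross-conjugated, so the S centre and the exocyclic methylene are kept.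

**Compound list**
1 | 2-methylprop-2-en-1-ol (methallyl alcohol) | C=C(C)CO | starting material
2 | (2E,6E)-1-bromo-3,7,11-trimethyldodeca-2,6,10-triene (farnesyl bromide) | BrC/C=C(\C)CC/C=C(\C)CCC=C(C)C | starting material
3 | lithium 2-(lithiomethyl)prop-2-en-1-olate (methallyl alcohol dianion) | [Li]CC(=C)CO[Li] | intermediate (not isolated)
4 | lithium (5E,9E)-6,10,14-trimethyl-2-methylidenepentadeca-5,9,13-trien-1-olate | C=C(CO[Li])CC/C=C(\C)CC/C=C(\C)CCC=C(C)C | intermediate (not isolated)
5 | (5E,9E)-6,10,14-trimethyl-2-methylidenepentadeca-5,9,13-trien-1-yl acetate | C=C(COC(C)=O)CC/C=C(\C)CC/C=C(\C)CCC=C(C)C | intermediate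
6 | ethyl 2-(hydroxymethyl)prop-2-enoate | C=C(CO)C(=O)OCC | starting material
7 | prop-2-en-1-yl acetate (allyl acetate) | C=CCOC(C)=O | starting material
8 | ethyl 2-formylprop-2-enoate | C=C(C=O)C(=O)OCC | intermediate (not isolated)
9 | ethyl (3S)-3-hydroxy-2-methylidenehex-5-enoate | C=C(C(=O)OCC)[C@@H](O)CC=C | intermediate
10 | zinc bis[(3S)-2-(ethoxycarbonyl)hexa-1,5-dien-3-olate] | C=C(C(=O)OCC)[C@H](CC=C)O[Zn]O[C@@H](CC=C)C(=C)C(=O)OCC | intermediate (not isolated)
11 | ethyl (3S)-2-methylidene-3-{[(5E,9E)-6,10,14-trimethyl-2-methylidenepentadeca-5,9,13-trien-1-yl]oxy}hex-5-enoate | C=C(C(=O)OCC)[C@@H](OCC(=C)CC/C=C(\C)CC/C=C(\C)CCC=C(C)C)CC=C | intermediate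
12 | ethyl 2-[(2S)-5-[(3E,7E)-4,8,12-trimethyltrideca-3,7,11-trien-1-yl]-3,6-dihydro-2H-pyran-2-yl]prop-2-enoate | C=C(C(=O)OCC)[C@@H]1CC=C(CC/C=C(\C)CC/C=C(\C)CCC=C(C)C)CO1 | intermediate
13 | 2-[(2S)-5-[(3E,7E)-4,8,12-trimethyltrideca-3,7,11-trien-1-yl]-3,6-dihydro-2H-pyran-2-yl]prop-2-enoic acid | C=C(C(=O)O)[C@@H]1CC=C(CC/C=C(\C)CC/C=C(\C)CCC=C(C)C)CO1 | target

**Step count:** 5 steps in total; longest linear sequence 4 steps (6 + 7 → 9 → 11 → 12 → 13).

**Steps most likely to fail**

Step 2 is the weakest. Enal 8 is a doubly activated acceptor, iridium hydride may reduce or isomerise the acrylate, and 6 can oligomerise by oxa-Michael addition under base; the sense of induction on this substrate is also a prediction, and the R ligand is used if it proves opposite. The fallback sets out from 6 and comes back at 13. 6 is silylated (TBSCl, imidazole, DMF) to ethyl 2-({[tert-butyl(dimethyl)silyl]oxy}methyl)prop-2-enoate F1 and reduced (iBu2AlH, CH2Cl2, −78 °C) to 2-({[tert-butyl(dimethyl)silyl]oxy}methyl)prop-2-en-1-ol F2, an ordinary allylic alcohol whose transient enal is no longer an acrylate. The same iridium allylation with 7 gives (3S)-2-({[tert-butyl(dimethyl)silyl]oxy}methyl)hexa-1,5-dien-3-ol F3. Etherification with 5 as above gives the silyl-protected diene ether F4, metathesis as above the silyl-protected dihydropyran F5, Bu4NF the allylic alcohol F6, MnO2 the enal F7, and NaClO2/NaH2PO4/2-methylbut-2-ene the acid 13.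

Step 3 is next. The 2-alkyl π-allyl palladium can lose a β-hydrogen to a diene, and the zinc alkoxide of an electron-poor allylic alcohol is a weak nucleophile. The fallback sets out from 4 and comes back at 11. The alkoxide 4 is quenched with methanesulfonyl chloride instead of acetic anhydride to give (5E,9E)-6,10,14-trimethyl-2-methylidenepentadeca-5,9,13-trien-1-yl methanesulfonate F8, which LiBr converts in the same flask into (5E,9E)-2-(bromomethyl)-6,10,14-trimethylpentadeca-1,5,9,13-tetraene F9. 9 is then O-alkylated directly with F9 and Ag2O (Et2O, dark, rt), a silver-assisted Williamson etherification without palladium, to give 11.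

Step 1 is third. SN2′ attack on 2 or Wurtz-type coupling would cut the yield, and the one-pot acetylation has to compete with excess dianion. The fallback sets out from 2 and comes back at 5. Acetoacetic ester alkylation of 2 (ethyl acetoacetate, NaOEt, EtOH) gives ethyl (4E,8E)-2-acetyl-5,9,13-trimethyltetradeca-4,8,12-trienoate F10, which is saponified and decarboxylated (aqueous NaOH, then acid and heat) to (5E,9E)-6,10,14-trimethylpentadeca-5,9,13-trien-2-one F11 (farnesylacetone). Corey–Chaykovsky methylenation (Me3SI, n-BuLi, THF) gives racemic 2-methyl-2-[(3E,7E)-4,8,12-trimethyltrideca-3,7,11-trien-1-yl]oxirane F12. LiNEt2 opens it by removal of a methyl proton to (5E,9E)-6,10,14-trimethyl-2-methylidenepentadeca-5,9,13-trien-1-ol F13, and Ac2O/pyridine gives 5.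

**Further compounds**
F1 | step 2 | ethyl 2-({[tert-butyl(dimethyl)silyl]oxy}methyl)prop-2-enoate | C=C(CO[Si](C)(C)C(C)(C)C)C(=O)OCC
F2 | step 2 | 2-({[tert-butyl(dimethyl)silyl]oxy}methyl)prop-2-en-1-ol | C=C(CO)CO[Si](C)(C)C(C)(C)C
F3 | step 2 | (3S)-2-({[tert-butyl(dimethyl)silyl]oxy}methyl)hexa-1,5-dien-3-ol | C=C(CO[Si](C)(C)C(C)(C)C)[C@@H](O)CC=C
F4 | step 2 | tert-butyl(dimethyl){[(3S)-2-methylidene-3-{[(5E,9E)-6,10,14-trimethyl-2-methylidenepentadeca-5,9,13-trien-1-yl]oxy}hex-5-en-1-yl]oxy}silane | C=C(CO[Si](C)(C)C(C)(C)C)[C@@H](OCC(=C)CC/C=C(\C)CC/C=C(\C)CCC=C(C)C)CC=C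
F5 | step 2 | tert-butyl(dimethyl)({2-[(2S)-5-[(3E,7E)-4,8,12-trimethyltrideca-3,7,11-trien-1-yl]-3,6-dihydro-2H-pyran-2-yl]prop-2-en-1-yl}oxy)silane | C=C(CO[Si](C)(C)C(C)(C)C)[C@@H]1CC=C(CC/C=C(\C)CC/C=C(\C)CCC=C(C)C)CO1
F6 | step 2 | 2-[(2S)-5-[(3E,7E)-4,8,12-trimethyltrideca-3,7,11-trien-1-yl]-3,6-dihydro-2H-pyran-2-yl]prop-2-en-1-ol | C=C(CO)[C@@H]1CC=C(CC/C=C(\C)CC/C=C(\C)CCC=C(C)C)CO1
F7 | step 2 | 2-[(2S)-5-[(3E,7E)-4,8,12-trimethyltrideca-3,7,11-trien-1-yl]-3,6-dihydro-2H-pyran-2-yl]prop-2-enal | C=C(C=O)[C@@H]1CC=C(CC/C=C(\C)CC/C=C(\C)CCC=C(C)C)CO1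
F8 | step 3 | (5E,9E)-6,10,14-trimethyl-2-methylidenepentadeca-5,9,13-trien-1-yl methanesulfonate | C=C(COS(C)(=O)=O)CC/C=C(\C)CC/C=C(\C)CCC=C(C)C
F9 | step 3 | (5E,9E)-2-(bromomethyl)-6,10,14-trimethylpentadeca-1,5,9,13-tetraene | C=C(CBr)CC/C=C(\C)CC/C=C(\C)CCC=C(C)C
F10 | step 1 | ethyl (4E,8E)-2-acetyl-5,9,13-trimethyltetradeca-4,8,12-trienoate | CCOC(=O)C(C(C)=O)C/C=C(\C)CC/C=C(\C)CCC=C(C)C
F11 | step 1 | (5E,9E)-6,10,14-trimethylpentadeca-5,9,13-trien-2-one | CC(=O)CC/C=C(\C)CC/C=C(\C)CCC=C(C)C
F12 | step 1 | 2-methyl-2-[(3E,7E)-4,8,12-trimethyltrideca-3,7,11-trien-1-yl]oxirane (racemic) | CC1(CC/C=C(\C)CC/C=C(\C)CCC=C(C)C)CO1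
F13 | step 1 | (5E,9E)-6,10,14-trimethyl-2-methylidenepentadeca-5,9,13-trien-1-ol | C=C(CO)CC/C=C(\C)CC/C=C(\C)CCC=C(C)C
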